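Amounts answer most of your question, so the flasks, readings and questions come first.

| flask | left-handed substrate | right-handed substrate | reagent | free catalyst | racemization catalyst | impurity | added ligand | remark | time |
|---|---|---|---|---|---|---|---|---|---|
| Monday's | 0.096 M | 0.096 M | 0.11 M | 0.48 mM | 4.8 mM | 3.4 mM | 0.39 mM | run made earlier |  |
| Wednesday's | 0.096 M | 0.096 M | 0.15 M | 0.48 mM | 4.8 mM | 3.4 mM | 0.39 mM | run made earlier |  |
| Saturday's | 0.096 M | 0.096 M | 0.17 M | 0.48 mM | 4.8 mM | 3.4 mM | 0.39 mM | run made earlier |  |
| elm | 0.096 M | 0.096 M | 0.211 M | 0.48 mM | 4.8 mM | 3.4 mM | 0.39 mM |  | 8.0 d |
| alder | 0.096 M | 0.096 M | 0.100 M | 0.48 mM | 4.8 mM | 3.4 mM | 0.39 mM |  | 8.0 d |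

- Monday's (time / d: right-handed substrate / %, left-handed substrate / %): 0.333: 47.0, 13.1; 0.833: 43.6, 8.5; 1.67: 37.9, 9.0; 4.00: 28.4, 14.8
- Wednesday's (time / d: right-handed substrate / %, left-handed substrate / %): 0.500: 44.8, 4.6; 1.25: 37.4, 3.6; 2.50: 29.8, 4.1; 4.00: 23.2, 4.5
- Saturday's (time / d: right-handed substrate / %, left-handed substrate / %): 0.500: 43.4, 3.1; 1.25: 36.9, 2.6; 2.50: 27.8, 2.7; 4.00: 21.1, 3.3

(readings scatter by 0.3 percentage points)

- free catalyst is single-handed; left-handed substrate and right-handed substrate are mirror images of each other, charged as a racemate, each of them at the stated concentration
- what may be going on: reagent + free catalyst + left-handed substrate -> free catalyst + left-handed product; reagent + free catalyst + right-handed substrate -> free catalyst + right-handed product; left-handed substrate + racemization catalyst <-> right-handed substrate + racemization catalyst; reagent -> decomposition product; racemization catalyst + impurity -> spent catalyst; free catalyst + added ligand <-> idle complex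
- an excess is the difference of the two amounts in percent of their sum
- an excess is below zero if the other one leads

1. the flask that ends with the higher excess of right-handed substrate over left-handed substrate among what is left of the two, or "neither" when 2 percentage points or less lies between them (elm / alder / neither)
2. excess of right-handed substrate over left-handed substrate among what is left of the two at the end, elm
3. excess of right-handed substrate over left-handed substrate among what is left of the two at the end, alder

1. Each substrate molecule that becomes product costs one reagent. Alder's reagent charge is 52.1 % of both substrates charged together, and that fraction of the charge is the reagent budget.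

2. Monday's readings test the budget: 56.8 % of the substrates are gone at 4.00 d, against a budget of 57.3 %.

3. Saturday's run has 75.6 % of the substrates gone at 4.00 d, against a budget of 88.5 %, and there reads 3.3 % of left-handed substrate against 21.1 % of right-handed substrate.

4. Near the end of its budget, Monday's left-handed substrate climbs from 9.0 % to 14.8 % while right-handed substrate falls, which reads as racemization refilling it.

5. Alder's budget is below the whole charge, so reagent is its limiting reagent: product stops near the budget, and the unreacted substrates drift towards equal amounts.

6. Elm's budget of 110 % exceeds the whole charge, so its reagent can keep removing left-handed substrate as racemization supplies it.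

7. This reckoning of mine gives elm as the leader and no figure for either excess. Your forecast supplies those: elm, with 74 % for elm and 6 % for alder, on the ground for alder that “Racemization then erases the excess”.

Elm ends at 81.3 % and alder at 5.67 %, so elm leads.

    reagent + free catalyst + left-handed substrate → free catalyst + left-handed product (k = 8010 /M²/h)
    reagent + free catalyst + right-handed substrate → free catalyst + right-handed product (k = 115 /M²/h)
    left-handed substrate + racemization catalyst ⇌ right-handed substrate + racemization catalyst, rate k3*[racemization catalyst]*[left-handed substrate] forward; the back reaction follows from the equilibrium constant (k = 5.64 /M/h)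
    reagent → decomposition product (k = 2.93 × 10⁻⁵ /h)
    racemization catalyst + impurity → spent catalyst (k = 219 /M/h)
    free catalyst + added ligand ⇌ idle complex (K = 5400 /M, k = 124 /M/h)

The forecast's elm figure lies 7.3 percentage points below the flask's. Alder has reacted 52.1 % of its substrates, against its budget of 52.1 %, with reagent at 0 % of its charge. A neighbour of elm charged with 0.053 M of reagent has a budget of 27.6 %, and its two products hold 27.6 % of the substrates. There, 35.5 % of left-handed substrate and 36.9 % of right-handed substrate stand at an excess of 1.86 %.

The numbers in the tables were generated by integration from invented constants; scatter was added.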